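## Retrosynthetic overview

1. Target 23 ⇒ Sonogashira disconnection of the C(sp)–C(sp2) bond of the enyne: dioxane alkyne 18 + (E)-vinyl iodide 22 (Takai olefination of dec-9-enal).
2. 18 ⇒ racemic 17 by hydrolase kinetic resolution, which fixes the absolute configuration at C3; C6 is tied to C3 because 17 is a single diastereomer.
3. Racemic 17 ⇒ cyclobutanol 12 + O2 + MeOH (three components). The dioxane carbons C3–C4–C5–C6 are the four carbons of a cyclobutane; the tertiary carbinol carbon (future ketal C6) sits next to the ring CH that carries the acetate arm (future C3). Alkoxyl-radical β-scission of that strained C–C bond, O2 capture and hemiperketal closure insert O–O into the four-membered ring.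
4. 12 ⇒ Grignard addition of a silyl-protected pentynyl unit to tert-butyl 2-(2-oxocyclobutyl)acetate 7 ⇐ aza-enolate alkylation of cyclobutanone.
5. Ring order: cyclobutane (bought as cyclobutanone) → 1,2-dioxane by a two-atom ring expansion; no other ring is formed.

Key step: step 5

Remarks on the chemistry:
- Ring numbering used throughout: O1, O2, C3 = CH bearing CH2CO2Me, C4, C5, C6 = ketal carbon (OMe and side chain). In this numbering the target is (3S,6R), with OMe cis to the acetate arm.
- The hydrolase in step 6 is not assigned in advance; it has to hydrolyse the (3R,6S)-ester faster.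
- Step 5 forms C3 as a racemate (planar radical), so the route relies on a resolution and gives at most half of the material from step 5 onward.

## Route

Step 1
Reactants: 1 cyclobutanone; 2 N,N-dimethylhydrazine
Product: 3 cyclobutanone N,N-dimethylhydrazone
Conditions: Me2NNH2 (1.2 equiv), AcOH (cat.), EtOH, 60 °C; distillation
Reagents that add atoms: none
Why: Acid-catalysed hydrazone condensation of an unhindered ketone gives the aza-enolate precursor and so avoids the self-aldol chemistry of cyclobutanone enolates.

Step 2
Reactants: 3 cyclobutanone N,N-dimethylhydrazone; 4 tert-butyl bromoacetate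
Product: 7 tert-butyl 2-(2-oxocyclobutyl)acetate (racemic), via aza-enolate 5 (not isolated), via alkylated hydrazone 6 (not isolated)
Conditions: LDA (commercial solution, 1.05 equiv), THF, −78 → 0 °C; 4, −78 °C → rt; then sat. aq. oxalic acid/Et2O, rt
Reagents that add atoms: water (O)
Why: Corey–Enders alkylation of the metalated hydrazone (SN2 on the α-bromo ester) followed by mild oxalic acid hydrolysis, which spares the tert-butyl ester; the new stereocentre is racemic and is erased in step 5.

Step 3
Reactants: 7 tert-butyl 2-(2-oxocyclobutyl)acetate; 8 (5-chloropent-1-yn-1-yl)trimethylsilane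
Product: 11 tert-butyl 2-{2-hydroxy-2-[5-(trimethylsilyl)pent-4-yn-1-yl]cyclobutyl}acetate (racemic diastereomer mixture), via Grignard reagent 9 (not isolated), via magnesium alkoxide 10 (not isolated)
Conditions: 8, Mg turnings (I2 activation), THF, reflux; then 7, THF, −78 °C; sat. aq. NH4Cl at −78 °C
Reagents that add atoms: none
Why: Grignard 1,2-addition to the strained, highly electrophilic cyclobutanone at −78 °C should outrun attack on the tert-butyl ester, and the bulky ester is chosen so that the tertiary magnesium alkoxide does not lactonise; the two stereocentres need no control because both are destroyed in step 5.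

Step 4
Reactants: 11 tert-butyl 2-{2-hydroxy-2-[5-(trimethylsilyl)pent-4-yn-1-yl]cyclobutyl}acetate
Product: 12 tert-butyl 2-[2-hydroxy-2-(pent-4-yn-1-yl)cyclobutyl]acetate (racemic diastereomer mixture)
Conditions: K2CO3 (cat.), MeOH, 0 °C → rt
Reagents that add atoms: none
Why: Base-catalysed protodesilylation of the alkynylsilane by methanolysis, placed before the peroxide exists so that no basic step is needed later on the base-sensitive β-peroxy ester; the tert-butyl ester and the hindered tertiary alcohol should be inert.

Step 5
Reactants: 12 tert-butyl 2-[2-hydroxy-2-(pent-4-yn-1-yl)cyclobutyl]acetate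
Product: 17 methyl 2-[(3S*,6R*)-6-methoxy-6-(pent-4-yn-1-yl)-1,2-dioxan-3-yl]acetate (racemic), via hydroperoxy ketone 13 (not isolated), via dioxanol 14 (not isolated), via tert-butyl ester ketal 15 (not isolated), via ketal acid 16 (not isolated)
Conditions: Co(acac)2 (20 mol %), O2 (1 atm), 1,2-dichloroethane, 40 °C; filtration through a silica plug; then HCl (ca. 3 M in MeOH), 0 °C → rt; the minor C6 epimer is removed by chromatography
Reagents that add atoms: dioxygen (O=O); methanol (CO)
Why: Co(II)/O2 turns the tertiary cyclobutanol into a Co(III) alkoxide and then its alkoxyl radical, which opens by β-scission of the strained C1–C2 ring bond; the secondary radical at the future C3 captures O2, the peroxyl radical is reduced to hydroperoxide 13 (Co(III)–OOR, protonolysis by the next molecule of 12), and 13 closes at once to dioxanol 14, which keeps the OOH away from cobalt. The closest known reaction type is the Co(acac)2/O2 oxidative ring expansion of cyclobutanols to 1,2-dioxanols (the four-ring counterpart of the cyclopropanol to 1,2-dioxolan-3-ol oxygenation), followed by the acid/MeOH peroxyketalisation used for 3-methoxy-1,2-dioxane cores. The 1,2-dioxane ring closes by 6-exo-trig addition of the hydroperoxide oxygen to the C6 ketone, so the four cyclobutane carbons become C3–C6 and O–O takes the place of the broken C–C bond. C3 arises from a planar radical and is therefore racemic (its absolute configuration is fixed in step 6), whereas C6 is set under thermodynamic control through the peroxycarbenium ion in acidic MeOH: axial OMe (anomeric effect) with the pentynyl chain and the C3 arm equatorial, which is the 3S*,6R* relative configuration of the target. The selectivity needed is scission toward the substituted ring carbon and not toward the ring CH2 or the side chain; ring strain (no relief on exocyclic cleavage) and the secondary versus primary radical should secure it, this being the substitution pattern for which the ring expansion is regioselective. The same methanolic HCl exchanges the tert-butyl for the methyl ester (loss of isobutene, Fischer esterification), so one operation should deliver ring, peroxide, ketal, ester and relative configuration.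

Step 6
Reactants: 17 methyl 2-[(3S*,6R*)-6-methoxy-6-(pent-4-yn-1-yl)-1,2-dioxan-3-yl]acetate (racemic)
Product: 18 methyl 2-[(3S,6R)-6-methoxy-6-(pent-4-yn-1-yl)-1,2-dioxan-3-yl]acetate
Conditions: a lipase chosen from a panel to leave the (3S,6R)-ester unreacted, phosphate buffer pH 7.0/MTBE, 30 °C, pH-stat, stopped slightly beyond half conversion; NaHCO3 extraction removes the acid
Reagents that add atoms: none
Why: Hydrolase-catalysed kinetic resolution of an ester whose stereocentre is the ring carbon β to the carbonyl and carries a ring oxygen, the reaction type known for 2-(oxacycloalkan-2-yl)acetates; the enzyme should tell the ring O from the ring CH2 at C3 and hydrolyse the (3R,6S)-ester, so the recovered ester has the (3S,6R) configuration (C6 follows C3), and neutral aqueous conditions should leave peroxide and ketal intact.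

Step 7
Reactants: 19 dec-9-enal; 20 iodoform
Product: 22 (E)-1-iodoundeca-1,10-diene, via dichromium carbenoid 21 (not isolated)
Conditions: CrCl2 (6 equiv), CHI3 (2 equiv), 1,4-dioxane/THF, 0 °C → rt
Reagents that add atoms: none
Why: Takai olefination: the gem-dichromium carbenoid adds to the aldehyde and eliminates to the (E)-vinyl iodide, the E geometry resulting from the anti arrangement in the β-oxido dichromium intermediate; the isolated terminal alkene is inert to Cr(II).

Step 8
Reactants: 18 methyl 2-[(3S,6R)-6-methoxy-6-(pent-4-yn-1-yl)-1,2-dioxan-3-yl]acetate; 22 (E)-1-iodoundeca-1,10-diene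
Product: 23 methyl 2-[(3S,6R)-6-[(6E)-hexadeca-6,15-dien-4-yn-1-yl]-6-methoxy-1,2-dioxan-3-yl]acetate
Conditions: PdCl2(PPh3)2 (5 mol %), CuI (10 mol %), i-Pr2NH (3 equiv), THF (degassed), rt
Reagents that add atoms: none
Why: Sonogashira sp–sp2 coupling at room temperature with retention of the (E)-alkene geometry; Pd/Cu couplings on 1,2-dioxane peroxyketals of this type have close precedent, the mild amine base should not open the ring by retro-oxa-Michael reaction, and both stereocentres are untouched.

## Compound list

1 | cyclobutanone | O=C1CCC1 | starting material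
2 | N,N-dimethylhydrazine | CN(C)N | starting material
3 | cyclobutanone N,N-dimethylhydrazone | CN(C)N=C1CCC1 | intermediate
4 | tert-butyl bromoacetate | CC(C)(C)OC(=O)CBr | starting material
5 | lithiated hydrazone (aza-enolate) | [Li+].CN(C)[N-]C1=CCC1 | intermediate (not isolated)
6 | tert-butyl 2-[2-(2,2-dimethylhydrazinylidene)cyclobutyl]acetate | CN(C)N=C1CCC1CC(=O)OC(C)(C)C | intermediate (not isolated)
7 | tert-butyl 2-(2-oxocyclobutyl)acetate (racemic) | O=C1CCC1CC(=O)OC(C)(C)C | intermediate
8 | (5-chloropent-1-yn-1-yl)trimethylsilane | C[Si](C)(C)C#CCCCCl | starting material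
9 | [5-(trimethylsilyl)pent-4-yn-1-yl]magnesium chloride | C[Si](C)(C)C#CCCC[Mg]Cl | intermediate (not isolated)
10 | chloromagnesium alkoxide of 11 | C[Si](C)(C)C#CCCCC1(O[Mg]Cl)CCC1CC(=O)OC(C)(C)C | intermediate (not isolated)
11 | tert-butyl 2-{2-hydroxy-2-[5-(trimethylsilyl)pent-4-yn-1-yl]cyclobutyl}acetate (racemic, diastereomer mixture) | C[Si](C)(C)C#CCCCC1(O)CCC1CC(=O)OC(C)(C)C | intermediate
12 | tert-butyl 2-[2-hydroxy-2-(pent-4-yn-1-yl)cyclobutyl]acetate (racemic, diastereomer mixture) | C#CCCCC1(O)CCC1CC(=O)OC(C)(C)C | intermediate
13 | tert-butyl 3-hydroperoxy-6-oxoundec-10-ynoate (racemic) | C#CCCCC(=O)CCC(OO)CC(=O)OC(C)(C)C | intermediate (not isolated)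
14 | tert-butyl 2-[6-hydroxy-6-(pent-4-yn-1-yl)-1,2-dioxan-3-yl]acetate (racemic, anomer mixture) | C#CCCCC1(O)CCC(CC(=O)OC(C)(C)C)OO1 | intermediate (not isolated)
15 | tert-butyl 2-[(3S*,6R*)-6-methoxy-6-(pent-4-yn-1-yl)-1,2-dioxan-3-yl]acetate (racemic, relative configuration shown) | C#CCCC[C@]1(OC)CC[C@@H](CC(=O)OC(C)(C)C)OO1 | intermediate (not isolated)
16 | 2-[(3S*,6R*)-6-methoxy-6-(pent-4-yn-1-yl)-1,2-dioxan-3-yl]acetic acid (racemic, relative configuration shown) | C#CCCC[C@]1(OC)CC[C@@H](CC(=O)O)OO1 | intermediate (not isolated)
17 | methyl 2-[(3S*,6R*)-6-methoxy-6-(pent-4-yn-1-yl)-1,2-dioxan-3-yl]acetate (racemic, relative configuration shown) | C#CCCC[C@]1(OC)CC[C@@H](CC(=O)OC)OO1 | intermediate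
18 | methyl 2-[(3S,6R)-6-methoxy-6-(pent-4-yn-1-yl)-1,2-dioxan-3-yl]acetate (single enantiomer) | C#CCCC[C@]1(OC)CC[C@@H](CC(=O)OC)OO1 | intermediate
19 | dec-9-enal | C=CCCCCCCCC=O | starting material
20 | iodoform | IC(I)I | starting material
21 | gem-dichromium carbenoid ICH(CrCl2)2 | IC([Cr](Cl)Cl)[Cr](Cl)Cl | intermediate (not isolated)
22 | (E)-1-iodoundeca-1,10-diene | C=CCCCCCCC/C=C/I | intermediate
23 | methyl 2-[(3S,6R)-6-[(6E)-hexadeca-6,15-dien-4-yn-1-yl]-6-methoxy-1,2-dioxan-3-yl]acetate | C=CCCCCCCC/C=C/C#CCCC[C@]1(OC)CC[C@@H](CC(=O)OC)OO1 | target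

## Step count and risks

Total: 8 steps. Longest linear sequence: 7 steps (1 → 2 → 3 → 4 → 5 → 6 → 8, from cyclobutanone); step 7 is a one-step branch.

Steps most likely to fail:

Step 6. The enzyme may discriminate poorly between the enantiomers, because the stereocentre is β to the ester and differs only in ring O versus ring CH2. The fallback is a classical resolution and sets out from 17. Saponification (LiOH, THF/H2O, 0 °C) should give the racemic acid 16. Fractional crystallisation with 1-phenylethylamine (whichever enantiomer gives the less soluble salt with the wanted acid) should give the 1-phenylethylammonium salt of the (3S,6R)-acid F1. Partition between dilute citric acid and EtOAc should free 2-[(3S,6R)-6-methoxy-6-(pent-4-yn-1-yl)-1,2-dioxan-3-yl]acetic acid F2. Esterification with TMSCHN2 (MeOH/toluene, 0 °C) comes back to the route at 18.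

Step 5. Cobalt may decompose the hydroperoxide before it cyclises, lactonisation of the cis-hydroxy ester may compete with alkoxyl radical formation, or the peroxyketal may fragment during the slow tert-butyl to methyl exchange in acid. The fallback builds the ring by oxa-Michael closure of a hydroperoxy ketal instead of ring expansion and sets out from Grignard reagent 9 (made from 8).
- Acylation of 9 with N-methoxy-N-methylpent-4-enamide (THF, 0 °C) should give 10-(trimethylsilyl)dec-1-en-9-yn-5-one F3.
- Cross-metathesis with methyl acrylate (Hoveyda–Grubbs II, CH2Cl2, 40 °C) should give methyl (E)-6-oxo-11-(trimethylsilyl)undec-2-en-10-ynoate F4.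
- Buffered protodesilylation (TBAF/AcOH, THF, 0 °C) should give methyl (E)-6-oxoundec-2-en-10-ynoate F5.
- Urea–H2O2 with Sc(OTf)3 in MeOH should give the hydroperoxy ketal, methyl (E)-6-hydroperoxy-6-methoxyundec-2-en-10-ynoate F6.
- Et2NH in CF3CH2OH should close the ring by 6-exo oxa-Michael addition; brief TsOH/MeOH equilibration of the C6 epimers and chromatography come back to the route at 17.

Step 8. Pd(0)/phosphine may reduce the O–O bond, or the amine may open the ring by retro-oxa-Michael reaction and epimerise C3. The fallback couples before the peroxide exists and sets out from 12 and 22. Sonogashira coupling under the conditions of step 8 should give tert-butyl 2-{2-[(6E)-hexadeca-6,15-dien-4-yn-1-yl]-2-hydroxycyclobutyl}acetate F7. The conditions of step 5 should then give, through the full-chain dioxanol tert-butyl 2-{6-[(6E)-hexadeca-6,15-dien-4-yn-1-yl]-6-hydroxy-1,2-dioxan-3-yl}acetate F8, the racemic target F9. The enzymatic resolution of step 6 applied to F9, with the lipase again chosen to leave the (3S,6R)-ester, comes back to the route at 23.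

Further compounds
F1 | step 6 | 1-phenylethylammonium 2-[(3S,6R)-6-methoxy-6-(pent-4-yn-1-yl)-1,2-dioxan-3-yl]acetate (amine stereochemistry not shown) | C#CCCC[C@]1(OC)CC[C@@H](CC(=O)[O-])OO1.CC([NH3+])c1ccccc1
F2 | step 6 | 2-[(3S,6R)-6-methoxy-6-(pent-4-yn-1-yl)-1,2-dioxan-3-yl]acetic acid (single enantiomer) | C#CCCC[C@]1(OC)CC[C@@H](CC(=O)O)OO1
F3 | step 5 | 10-(trimethylsilyl)dec-1-en-9-yn-5-one | C=CCCC(=O)CCCC#C[Si](C)(C)C
F4 | step 5 | methyl (E)-6-oxo-11-(trimethylsilyl)undec-2-en-10-ynoate | COC(=O)/C=C/CCC(=O)CCCC#C[Si](C)(C)C
F5 | step 5 | methyl (E)-6-oxoundec-2-en-10-ynoate | COC(=O)/C=C/CCC(=O)CCCC#C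
F6 | step 5 | methyl (E)-6-hydroperoxy-6-methoxyundec-2-en-10-ynoate (racemic) | COC(=O)/C=C/CCC(OC)(OO)CCCC#C
F7 | step 8 | tert-butyl 2-{2-[(6E)-hexadeca-6,15-dien-4-yn-1-yl]-2-hydroxycyclobutyl}acetate (racemic, diastereomer mixture) | C=CCCCCCCC/C=C/C#CCCCC1(O)CCC1CC(=O)OC(C)(C)C
F8 | step 8 | tert-butyl 2-{6-[(6E)-hexadeca-6,15-dien-4-yn-1-yl]-6-hydroxy-1,2-dioxan-3-yl}acetate (racemic) | C=CCCCCCCC/C=C/C#CCCCC1(O)CCC(CC(=O)OC(C)(C)C)OO1
F9 | step 8 | racemic target (relative configuration shown) | C=CCCCCCCC/C=C/C#CCCC[C@]1(OC)CC[C@@H](CC(=O)OC)OO1
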